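**Retrosynthetic overview**
1. The strategy rests on ring A, the benzoic acid ring: CO2H at C1, OMe at C2, the (R)-CH(OH)CH2C(CH3)2OH chain at C3, H at C4 and C5, and the O–ring B ether at C6. These are four contiguous substituents with the C2 and C6 oxygens meta across C1, and the ether oxygen is flanked by C1 on ring A and by C2'–OH and C6'–CH2OH on ring B.
2. Late simplification: C1–CO2H from C1–CH2OPMB, C2–OMe from C2–OH; the ring-B phenol is carried as a benzyl ether, the ring-B CH2OH as a TIPS ether and the side-chain 1,3-diol as a di-tert-butylsilylene, so the last step is a fluoride deprotection and not an acid hydrolysis next to the ionisable benzylic carbinol.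
3. Key disconnection (ring A, made last and de novo): C1–C2 and C5–C6 by ketene–alkyne [2+2] and C2–C3 by six-electron electrocyclisation, from an α'-diazo enone (C2 to C5 plus the stereocentre) and an aryl ynol ether PMBOCH2–C≡C–O–ring B (C1 and C6).
4. The diazo enone comes from (R)-benzyl glycidyl ether (chiral pool). The ynol ether comes from 2-hydroxy-3-methoxy-5-methylbenzaldehyde and trichloroethylene through a dichlorovinyl ether and a lithium aryloxyacetylide, so the hindered ether oxygen is attached to an sp carbon and no arene–oxygen coupling is needed.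
5. Ring order: ring B is bought as an arene; ring A is the only ring constructed.

Key step: step 14

Remark: 2-hydroxy-3-methoxy-5-methylbenzaldehyde is taken as a catalogue compound; it is otherwise one step from 2-methoxy-4-methylphenol by MgCl2/Et3N/paraformaldehyde ortho-formylation.

Abbreviations in names: Sil = (4R)-2,2-di-tert-butyl-6,6-dimethyl-1,3,2-dioxasilinan-4-yl; ArB = 2-(benzyloxy)-4-methyl-6-{[tri(propan-2-yl)silyl]oxymethyl}phenyl; PMB = 4-methoxybenzyl; TIPS = tri(propan-2-yl)silyl. Ring-A locants C1 to C6 are those of the target benzoic acid.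

**Side-chain fragment**

Step 1
Reactants: 1 (R)-benzyl glycidyl ether
Product: 2 (2R)-1-(benzyloxy)-4-methylpent-4-en-2-ol
Conditions: CH2=C(CH3)MgBr, CuI (10 mol%), THF, −30 → 0 °C; aq. NH4Cl
Reagents that add atoms: isopropenylmagnesium bromide CC(=C)[Mg]Br
Why: Copper-catalysed Grignard opening of a terminal epoxide is SN2 at the unsubstituted CH2, so the C–O stereocentre of 1 is carried over unchanged as the (R)-carbinol.

Step 2
Reactants: 2 (2R)-1-(benzyloxy)-4-methylpent-4-en-2-ol
Product: 3 (2R)-1-(benzyloxy)-4-methylpentane-2,4-diol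
Conditions: Co(acac)2 (20 mol%), PhSiH3, O2 (1 atm), THF, rt; aq. Na2S2O3
Reagents that add atoms: dioxygen O=O
Why: Mukaiyama hydration (hydrogen-atom transfer from a cobalt hydride to the 1,1-disubstituted alkene, capture of the tertiary radical by O2, reduction of the peroxide) should give the Markovnikov tertiary alcohol without touching the benzyl ether or the stereocentre.

Step 3
Reactants: 3 (2R)-1-(benzyloxy)-4-methylpentane-2,4-diol
Product: 4 (4R)-4-[(benzyloxy)methyl]-2,2-di-tert-butyl-6,6-dimethyl-1,3,2-dioxasilinane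
Conditions: tBu2Si(OTf)2, 2,6-lutidine, CH2Cl2, 0 → 40 °C
Reagents that add atoms: di-tert-butylsilyl bis(trifluoromethanesulfonate) CC(C)(C)[Si](OS(=O)(=O)C(F)(F)F)(OS(=O)(=O)C(F)(F)F)C(C)(C)C
Why: The silyl ditriflate silylates the secondary hydroxyl and the tethered silyl triflate then closes on the tertiary hydroxyl to the six-membered silylene (cyclic silyl protection of a 1,3-diol), a group that fluoride removes at the end without acid.

Step 4
Reactants: 4 (4R)-4-[(benzyloxy)methyl]-2,2-di-tert-butyl-6,6-dimethyl-1,3,2-dioxasilinane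
Product: 5 Sil-methanol
Conditions: H2 (1 atm), Pd/C, EtOAc, rt
Reagents that add atoms: none
Why: Catalytic hydrogenolysis cleaves the primary alkyl benzyl ether, while the silylene has no benzylic C–O bond and is inert.

Step 5
Reactants: 5 Sil-methanol
Product: 7 (3E)-4-Sil-but-3-en-2-one, via aldehyde 6 (not isolated)
Conditions: Dess–Martin periodinane, NaHCO3, CH2Cl2, 0 °C → rt; then Ph3P=CHC(O)CH3, rt
Reagents that add atoms: 1-(triphenylphosphoranylidene)propan-2-one CC(=O)C=P(c1ccccc1)(c1ccccc1)c1ccccc1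
Why: Dess–Martin oxidation gives the epimerisable α-silyloxy aldehyde, which is trapped in the same flask by the neutral acetyl-stabilised ylide in an E-selective Wittig olefination, so the stereocentre never meets base.

Step 6
Reactants: 7 (3E)-4-Sil-but-3-en-2-one
Product: 9 (3E)-1-diazo-4-Sil-but-3-en-2-one, via trifluoroacetyl diketone 8 (not isolated)
Conditions: LiN(SiMe3)2, THF, −78 °C; CF3CO2CH2CF3; then MsN3, Et3N, H2O (1 equiv), MeCN, rt
Reagents that add atoms: methanesulfonyl azide CS(=O)(=O)N=[N+]=[N-]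
Why: Kinetic enolisation of the methyl ketone and Claisen trifluoroacetylation activate the methyl group for Regitz-type detrifluoroacetylative diazo transfer, the standard entry to α'-diazo enones, under which the γ-stereocentre is not deprotonated.

**Ring-B ynol ether**

Step 7
Reactants: 10 2-hydroxy-3-methoxy-5-methylbenzaldehyde
Product: 11 2,3-dihydroxy-5-methylbenzaldehyde
Conditions: BBr3, CH2Cl2, −78 → 0 °C; H2O
Reagents that add atoms: none
Why: BBr3 cleaves the aryl methyl ether (Lewis acid-assisted SN2 demethylation) to the catechol, a routine reaction of ortho-vanillin-type aldehydes.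

Step 8
Reactants: 11 2,3-dihydroxy-5-methylbenzaldehyde
Product: 12 3-(benzyloxy)-2-hydroxy-5-methylbenzaldehyde
Conditions: NaH (2.2 equiv), DMSO, 20 °C; BnBr (1.0 equiv); dilute HCl
Reagents that add atoms: benzyl bromide BrCc1ccccc1
Why: In the dianion the C3 phenoxide is neither conjugated with nor chelated to the aldehyde and is the more nucleophilic oxygen, so one equivalent of benzyl bromide should give the 3-O-benzyl ether selectively (Williamson etherification).

Step 9
Reactants: 12 3-(benzyloxy)-2-hydroxy-5-methylbenzaldehyde; 13 trichloroethylene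
Product: 15 3-(benzyloxy)-2-{[(E)-1,2-dichloroethenyl]oxy}-5-methylbenzaldehyde, via dichloroacetylene 14 (not isolated)
Conditions: K2CO3, DMF, 70 °C
Reagents that add atoms: none
Why: K2CO3 dehydrochlorinates 13 to dichloroacetylene, to which the phenoxide adds anti (nucleophilic vinylation) to give the (E)-1,2-dichlorovinyl ether, so the hindered C–O bond is made on an unhindered sp carbon.

Step 10
Reactants: 15 3-(benzyloxy)-2-{[(E)-1,2-dichloroethenyl]oxy}-5-methylbenzaldehyde
Product: 16 [3-(benzyloxy)-2-{[(E)-1,2-dichloroethenyl]oxy}-5-methylphenyl]methanol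
Conditions: NaBH4, THF/MeOH, 0 °C
Reagents that add atoms: none
Why: NaBH4 reduces the aldehyde chemoselectively (hydride 1,2-addition); the dichlorovinyl ether is inert to borohydride.

Step 11
Reactants: 16 [3-(benzyloxy)-2-{[(E)-1,2-dichloroethenyl]oxy}-5-methylphenyl]methanol
Product: 17 {[3-(benzyloxy)-2-{[(E)-1,2-dichloroethenyl]oxy}-5-methylphenyl]methoxy}tri(propan-2-yl)silane
Conditions: iPr3SiCl, imidazole, DMF, rt
Reagents that add atoms: chlorotri(propan-2-yl)silane CC(C)[Si](Cl)(C(C)C)C(C)C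
Why: Silylation of the primary benzylic alcohol gives a TIPS ether that is stable to base and to organolithium reagents.

Step 12
Reactants: 17 {[3-(benzyloxy)-2-{[(E)-1,2-dichloroethenyl]oxy}-5-methylphenyl]methoxy}tri(propan-2-yl)silane
Product: 20 3-(ArB-oxy)prop-2-yn-1-ol, via chloroethynyl ether 18 (not isolated), via lithium aryloxyacetylide 19 (not isolated)
Conditions: n-BuLi (2.3 equiv), THF, −78 → −40 °C; (CH2O)n, −78 °C → rt; aq. NH4Cl/NaHCO3
Reagents that add atoms: formaldehyde (from paraformaldehyde) C=O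
Why: n-BuLi deprotonates the vinylic C–H, the chlorovinyllithium loses LiCl to the chloroethynyl ether and lithium–chlorine exchange gives the lithium aryloxyacetylide (dichlorovinyl ether route to ynol ethers), which adds to formaldehyde.

Step 13
Reactants: 20 3-(ArB-oxy)prop-2-yn-1-ol
Product: 21 ArB 3-(PMB-oxy)prop-1-yn-1-yl ether
Conditions: NaH, 4-MeOC6H4CH2Cl, Bu4NI (cat.), THF/DMF, 0 °C → rt
Reagents that add atoms: 4-methoxybenzyl chloride COc1ccc(CCl)cc1
Why: Williamson etherification of the primary propargylic alkoxide installs the PMB group under basic conditions, so the acid-sensitive ynol ether never meets acid.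

**Key step and endgame**

Step 14
Reactants: 9 (3E)-1-diazo-4-Sil-but-3-en-2-one; 21 ArB 3-(PMB-oxy)prop-1-yn-1-yl ether
Product: 26 3-(ArB-oxy)-6-Sil-2-[(PMB-oxy)methyl]phenol, via vinylketene 22 (not isolated), via 4-vinylcyclobutenone 23 (not isolated), via dienylketene 24 (not isolated), via cyclohexa-2,4-dienone 25 (not isolated)
Conditions: 21 (1.0 equiv), 9 (1.5 equiv, added in portions), hν (medium-pressure Hg lamp, Pyrex filter, λ > 300 nm), ClCH2CH2Cl, 25 °C; then 80 °C in the dark
Reagents that add atoms: none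
Why: Light induces Wolff rearrangement of 9 to vinylketene 22, whose electrophilic carbonyl carbon is attacked by the nucleophilic alkyne carbon of 21 (the one bearing CH2OPMB, remote from oxygen) in a [2+2] cycloaddition that forms C1–C2 and C5–C6 and gives 4-vinylcyclobutenone 23. Four-electron electrocyclic opening of 23 (light or heat) gives dienylketene 24, and ring A closes by thermal disrotatory six-electron electrocyclisation forming C2–C3 to cyclohexadienone 25, which tautomerises to phenol 26. The closest known reaction type is the Danheiser benzannulation of photochemically generated vinylketenes with alkoxy- and siloxyalkynes, here run with an aryl ynol ether, which has no β-hydrogen and so cannot undergo the retro-ene loss of alkene that limits alkyl ynol ethers on heating. No stereocentre is created: the (R)-carbinol centre lies outside the pericyclic array and the transient sp3 centres of 23 and 25 vanish on aromatisation. The step needs only [2+2] regiochemistry, fixed by the O–C≡C polarisation of 21 so that CH2OPMB ends ortho and the aryloxy group meta to the new hydroxyl, and selective excitation of the diazo enone, secured by the Pyrex cut-off that keeps the aryl ether chromophores dark.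

Step 15
Reactants: 26 3-(ArB-oxy)-6-Sil-2-[(PMB-oxy)methyl]phenol
Product: 27 (4R)-4-{4-(ArB-oxy)-2-methoxy-3-[(PMB-oxy)methyl]phenyl}-2,2-di-tert-butyl-6,6-dimethyl-1,3,2-dioxasilinane
Conditions: MeI, K2CO3, DMF, rt
Reagents that add atoms: iodomethane CI
Why: The hindered phenoxide is O-methylated by iodomethane in a dipolar aprotic solvent (Williamson etherification); silyl, benzyl and PMB ethers are unaffected.

Step 16
Reactants: 27 (4R)-4-{4-(ArB-oxy)-2-methoxy-3-[(PMB-oxy)methyl]phenyl}-2,2-di-tert-butyl-6,6-dimethyl-1,3,2-dioxasilinane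
Product: 28 [6-(ArB-oxy)-2-methoxy-3-Sil-phenyl]methanol
Conditions: DDQ, CH2Cl2/pH 7 phosphate buffer, 0 °C
Reagents that add atoms: none
Why: DDQ oxidises the electron-rich PMB ether to an oxocarbenium ion that water hydrolyses (oxidative PMB cleavage); the benzyl ether, the TIPS ether and the buffered silylene should survive.

Step 17
Reactants: 28 [6-(ArB-oxy)-2-methoxy-3-Sil-phenyl]methanol
Product: 29 6-(ArB-oxy)-2-methoxy-3-Sil-benzaldehyde
Conditions: Dess–Martin periodinane, NaHCO3, CH2Cl2, rt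
Reagents that add atoms: none
Why: Dess–Martin oxidation converts the primary benzylic alcohol to the aldehyde under buffered, non-acidic conditions.

Step 18
Reactants: 29 6-(ArB-oxy)-2-methoxy-3-Sil-benzaldehyde
Product: 30 6-(ArB-oxy)-2-methoxy-3-Sil-benzoic acid
Conditions: NaClO2, NaH2PO4, 2-methyl-2-butene, t-BuOH/H2O, rt
Reagents that add atoms: sodium chlorite [Na+].[O-]Cl=O
Why: Pinnick oxidation (chlorous acid, with hypochlorous acid scavenged by 2-methyl-2-butene) takes the hindered 2,6-disubstituted benzaldehyde to the acid without chlorinating the electron-rich rings.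

Step 19
Reactants: 30 6-(ArB-oxy)-2-methoxy-3-Sil-benzoic acid
Product: 31 6-[2-hydroxy-4-methyl-6-(TIPS-oxymethyl)phenoxy]-2-methoxy-3-Sil-benzoic acid
Conditions: H2 (1 atm), Pd/C, EtOAc, rt
Reagents that add atoms: none
Why: Hydrogenolysis cleaves the aryl benzyl ether quickly, while the two benzylic oxygens are capped as bulky silyl ethers and should resist C–O hydrogenolysis in a non-acidic solvent.

Step 20
Reactants: 31 6-[2-hydroxy-4-methyl-6-(TIPS-oxymethyl)phenoxy]-2-methoxy-3-Sil-benzoic acid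
Product: 32 3-[(1R)-1,3-dihydroxy-3-methylbutyl]-6-[2-hydroxy-6-(hydroxymethyl)-4-methylphenoxy]-2-methoxybenzoic acid
Conditions: HF·pyridine, pyridine, THF, 0 °C → rt
Reagents that add atoms: none
Why: Fluoride cleaves both the TIPS ether and the di-tert-butylsilylene (Si–F bond formation), and the pyridine buffer keeps the medium too weakly acidic to ionise the para-aryloxy-activated benzylic carbinol, so the (R) centre should be retained.

**Compound list**
1 | (R)-benzyl glycidyl ether, (2R)-2-[(benzyloxy)methyl]oxirane | C(OCc1ccccc1)[C@H]1CO1 | starting material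
2 | (2R)-1-(benzyloxy)-4-methylpent-4-en-2-ol | C(OCc1ccccc1)[C@H](O)CC(C)=C | intermediate
3 | (2R)-1-(benzyloxy)-4-methylpentane-2,4-diol | C(OCc1ccccc1)[C@H](O)CC(C)(C)O | intermediate
4 | (4R)-4-[(benzyloxy)methyl]-2,2-di-tert-butyl-6,6-dimethyl-1,3,2-dioxasilinane | C(OCc1ccccc1)[C@H]1CC(C)(C)O[Si](C(C)(C)C)(C(C)(C)C)O1 | intermediate
5 | [(4R)-2,2-di-tert-butyl-6,6-dimethyl-1,3,2-dioxasilinan-4-yl]methanol | OC[C@H]1CC(C)(C)O[Si](C(C)(C)C)(C(C)(C)C)O1 | intermediate
6 | (4R)-2,2-di-tert-butyl-6,6-dimethyl-1,3,2-dioxasilinane-4-carbaldehyde | O=C[C@H]1CC(C)(C)O[Si](C(C)(C)C)(C(C)(C)C)O1 | intermediate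
7 | (3E)-4-[(4R)-2,2-di-tert-butyl-6,6-dimethyl-1,3,2-dioxasilinan-4-yl]but-3-en-2-one | CC(=O)/C=C/[C@H]1CC(C)(C)O[Si](C(C)(C)C)(C(C)(C)C)O1 | intermediate
8 | (5E)-6-[(4R)-2,2-di-tert-butyl-6,6-dimethyl-1,3,2-dioxasilinan-4-yl]-1,1,1-trifluorohex-5-ene-2,4-dione | FC(F)(F)C(=O)CC(=O)/C=C/[C@H]1CC(C)(C)O[Si](C(C)(C)C)(C(C)(C)C)O1 | intermediate
9 | (3E)-1-diazo-4-[(4R)-2,2-di-tert-butyl-6,6-dimethyl-1,3,2-dioxasilinan-4-yl]but-3-en-2-one | [N-]=[N+]=CC(=O)/C=C/[C@H]1CC(C)(C)O[Si](C(C)(C)C)(C(C)(C)C)O1 | intermediate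
10 | 2-hydroxy-3-methoxy-5-methylbenzaldehyde | COc1cc(C)cc(C=O)c1O | starting material
11 | 2,3-dihydroxy-5-methylbenzaldehyde | Oc1cc(C)cc(C=O)c1O | intermediate
12 | 3-(benzyloxy)-2-hydroxy-5-methylbenzaldehyde | O=Cc1cc(C)cc(OCc2ccccc2)c1O | intermediate
13 | trichloroethylene | ClC=C(Cl)Cl | starting material
14 | dichloroacetylene | ClC#CCl | intermediate
15 | 3-(benzyloxy)-2-{[(E)-1,2-dichloroethenyl]oxy}-5-methylbenzaldehyde | O=Cc1cc(C)cc(OCc2ccccc2)c1O/C(Cl)=C\Cl | intermediate
16 | [3-(benzyloxy)-2-{[(E)-1,2-dichloroethenyl]oxy}-5-methylphenyl]methanol | OCc1cc(C)cc(OCc2ccccc2)c1O/C(Cl)=C\Cl | intermediate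
17 | {[3-(benzyloxy)-2-{[(E)-1,2-dichloroethenyl]oxy}-5-methylphenyl]methoxy}tri(propan-2-yl)silane | CC(C)[Si](C(C)C)(C(C)C)OCc1cc(C)cc(OCc2ccccc2)c1O/C(Cl)=C\Cl | intermediate
18 | {[3-(benzyloxy)-2-[(chloroethynyl)oxy]-5-methylphenyl]methoxy}tri(propan-2-yl)silane | CC(C)[Si](C(C)C)(C(C)C)OCc1cc(C)cc(OCc2ccccc2)c1OC#CCl | intermediate
19 | lithium 2-[2-(benzyloxy)-4-methyl-6-{[tri(propan-2-yl)silyl]oxymethyl}phenoxy]ethynide | CC(C)[Si](C(C)C)(C(C)C)OCc1cc(C)cc(OCc2ccccc2)c1OC#C[Li] | intermediate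
20 | 3-[2-(benzyloxy)-4-methyl-6-{[tri(propan-2-yl)silyl]oxymethyl}phenoxy]prop-2-yn-1-ol | CC(C)[Si](C(C)C)(C(C)C)OCc1cc(C)cc(OCc2ccccc2)c1OC#CCO | intermediate
21 | {[3-(benzyloxy)-2-({3-[(4-methoxybenzyl)oxy]prop-1-yn-1-yl}oxy)-5-methylphenyl]methoxy}tri(propan-2-yl)silane | COc1ccc(COCC#COc2c(OCc3ccccc3)cc(C)cc2CO[Si](C(C)C)(C(C)C)C(C)C)cc1 | intermediate
22 | (3E)-4-[(4R)-2,2-di-tert-butyl-6,6-dimethyl-1,3,2-dioxasilinan-4-yl]buta-1,3-dien-1-one | O=C=C/C=C/[C@H]1CC(C)(C)O[Si](C(C)(C)C)(C(C)(C)C)O1 | intermediate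
23 | 3-[2-(benzyloxy)-4-methyl-6-{[tri(propan-2-yl)silyl]oxymethyl}phenoxy]-4-{(E)-2-[(4R)-2,2-di-tert-butyl-6,6-dimethyl-1,3,2-dioxasilinan-4-yl]ethenyl}-2-{[(4-methoxybenzyl)oxy]methyl}cyclobut-2-en-1-one (both configurations at the ring sp3 carbon) | O=C1C(COCc2ccc(OC)cc2)=C(Oc2c(OCc3ccccc3)cc(C)cc2CO[Si](C(C)C)(C(C)C)C(C)C)C1/C=C/[C@H]1CC(C)(C)O[Si](C(C)(C)C)(C(C)(C)C)O1 | intermediate
24 | (3E,5E)-3-[2-(benzyloxy)-4-methyl-6-{[tri(propan-2-yl)silyl]oxymethyl}phenoxy]-6-[(4R)-2,2-di-tert-butyl-6,6-dimethyl-1,3,2-dioxasilinan-4-yl]-2-{[(4-methoxybenzyl)oxy]methyl}hexa-1,3,5-trien-1-one | O=C=C(COCc1ccc(OC)cc1)/C(Oc1c(OCc2ccccc2)cc(C)cc1CO[Si](C(C)C)(C(C)C)C(C)C)=C\C=C\[C@H]1CC(C)(C)O[Si](C(C)(C)C)(C(C)(C)C)O1 | intermediate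
25 | 3-[2-(benzyloxy)-4-methyl-6-{[tri(propan-2-yl)silyl]oxymethyl}phenoxy]-6-[(4R)-2,2-di-tert-butyl-6,6-dimethyl-1,3,2-dioxasilinan-4-yl]-2-{[(4-methoxybenzyl)oxy]methyl}cyclohexa-2,4-dien-1-one (both configurations at C6) | O=C1C(COCc2ccc(OC)cc2)=C(Oc2c(OCc3ccccc3)cc(C)cc2CO[Si](C(C)C)(C(C)C)C(C)C)C=CC1[C@H]1CC(C)(C)O[Si](C(C)(C)C)(C(C)(C)C)O1 | intermediate
26 | 3-[2-(benzyloxy)-4-methyl-6-{[tri(propan-2-yl)silyl]oxymethyl}phenoxy]-6-[(4R)-2,2-di-tert-butyl-6,6-dimethyl-1,3,2-dioxasilinan-4-yl]-2-{[(4-methoxybenzyl)oxy]methyl}phenol | Oc1c([C@H]2CC(C)(C)O[Si](C(C)(C)C)(C(C)(C)C)O2)ccc(Oc2c(OCc3ccccc3)cc(C)cc2CO[Si](C(C)C)(C(C)C)C(C)C)c1COCc1ccc(OC)cc1 | intermediate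
27 | (4R)-4-{4-[2-(benzyloxy)-4-methyl-6-{[tri(propan-2-yl)silyl]oxymethyl}phenoxy]-2-methoxy-3-{[(4-methoxybenzyl)oxy]methyl}phenyl}-2,2-di-tert-butyl-6,6-dimethyl-1,3,2-dioxasilinane | COc1c([C@H]2CC(C)(C)O[Si](C(C)(C)C)(C(C)(C)C)O2)ccc(Oc2c(OCc3ccccc3)cc(C)cc2CO[Si](C(C)C)(C(C)C)C(C)C)c1COCc1ccc(OC)cc1 | intermediate
28 | {6-[2-(benzyloxy)-4-methyl-6-{[tri(propan-2-yl)silyl]oxymethyl}phenoxy]-3-[(4R)-2,2-di-tert-butyl-6,6-dimethyl-1,3,2-dioxasilinan-4-yl]-2-methoxyphenyl}methanol | COc1c([C@H]2CC(C)(C)O[Si](C(C)(C)C)(C(C)(C)C)O2)ccc(Oc2c(OCc3ccccc3)cc(C)cc2CO[Si](C(C)C)(C(C)C)C(C)C)c1CO | intermediate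
29 | 6-[2-(benzyloxy)-4-methyl-6-{[tri(propan-2-yl)silyl]oxymethyl}phenoxy]-3-[(4R)-2,2-di-tert-butyl-6,6-dimethyl-1,3,2-dioxasilinan-4-yl]-2-methoxybenzaldehyde | COc1c([C@H]2CC(C)(C)O[Si](C(C)(C)C)(C(C)(C)C)O2)ccc(Oc2c(OCc3ccccc3)cc(C)cc2CO[Si](C(C)C)(C(C)C)C(C)C)c1C=O | intermediate
30 | 6-[2-(benzyloxy)-4-methyl-6-{[tri(propan-2-yl)silyl]oxymethyl}phenoxy]-3-[(4R)-2,2-di-tert-butyl-6,6-dimethyl-1,3,2-dioxasilinan-4-yl]-2-methoxybenzoic acid | COc1c([C@H]2CC(C)(C)O[Si](C(C)(C)C)(C(C)(C)C)O2)ccc(Oc2c(OCc3ccccc3)cc(C)cc2CO[Si](C(C)C)(C(C)C)C(C)C)c1C(=O)O | intermediate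
31 | 3-[(4R)-2,2-di-tert-butyl-6,6-dimethyl-1,3,2-dioxasilinan-4-yl]-6-[2-hydroxy-4-methyl-6-{[tri(propan-2-yl)silyl]oxymethyl}phenoxy]-2-methoxybenzoic acid | COc1c([C@H]2CC(C)(C)O[Si](C(C)(C)C)(C(C)(C)C)O2)ccc(Oc2c(O)cc(C)cc2CO[Si](C(C)C)(C(C)C)C(C)C)c1C(=O)O | intermediate
32 | 3-[(1R)-1,3-dihydroxy-3-methylbutyl]-6-[2-hydroxy-6-(hydroxymethyl)-4-methylphenoxy]-2-methoxybenzoic acid (CNP0452050.1) | COc1c([C@H](O)CC(C)(C)O)ccc(Oc2c(O)cc(C)cc2CO)c1C(=O)O | target

**Step count**
Total: 20 steps (one-flask sequences counted once). Longest linear sequence: 14 steps (10 → 32, steps 7 to 20); the side-chain branch is 6 steps to 9.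

**Steps most likely to fail, with fallbacks**

Step 14. The vinylketene may be lost to dimerisation or to acylation of the product phenol before the only moderately nucleophilic aryl ynol ether captures it, and prolonged irradiation may degrade the aryl ether partner. The fallback sets out from 9 and comes back at 26. It separates ketene generation from light and from the alkyne. Compound 9 is photolysed alone in THF/H2O, so that water traps the ketene and gives (3E)-4-Sil-but-3-enoic acid F1. This is converted under neutral conditions with 1-chloro-N,N,2-trimethylprop-1-en-1-amine into (3E)-4-Sil-but-3-enoyl chloride F2. Slow addition of F2 to 21 and Et3N in toluene (25 → 80 °C, dark) generates the same vinylketene 22 by dehydrochlorination at a low stationary concentration in the presence of the full charge of ynol ether. The [2+2] addition, ring opening and electrocyclisation then lead to 26 as in the main step.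

Step 12. The lithium acetylide may be captured incompletely by slowly depolymerising paraformaldehyde, and the 3-aryloxypropargyl alcohol may undergo acid-triggered Meyer–Schuster-type rearrangement on work-up or on silica. The fallback sets out from 17 and comes back at 21. The acetylide 19 is generated as before but quenched with 4-methoxybenzyl chloromethyl ether (COc1ccc(COCCl)cc1, made from the methylthiomethyl ether of 4-methoxybenzyl alcohol and SO2Cl2). Direct C-alkylation gives 21 in one flask, so the free propargylic alcohol never exists and step 13 is skipped.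

Step 9. The phenoxide of 12 is chelated, conjugated with the aldehyde and di-ortho-substituted, so its addition to dichloroacetylene may be sluggish, with base-induced degradation of the aldehyde on long heating. The fallback sets out from 12 and comes back at 17. The order of events is changed so that a non-conjugated phenoxide is vinylated. NaBH4 reduction of 12 gives 2-(benzyloxy)-6-(hydroxymethyl)-4-methylphenol F3. Selective silylation of its primary hydroxyl (iPr3SiCl, imidazole, CH2Cl2, 0 °C; a silyl group on the hindered phenol would migrate to the alkoxide) gives 2-(benzyloxy)-4-methyl-6-{[tri(propan-2-yl)silyl]oxymethyl}phenol F4. Its potassium phenoxide (KH, THF) is then treated with 13 (−78 °C → rt) to give 17.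

**Further compounds**
F1 | step 14 | (3E)-4-[(4R)-2,2-di-tert-butyl-6,6-dimethyl-1,3,2-dioxasilinan-4-yl]but-3-enoic acid | OC(=O)C/C=C/[C@H]1CC(C)(C)O[Si](C(C)(C)C)(C(C)(C)C)O1
F2 | step 14 | (3E)-4-[(4R)-2,2-di-tert-butyl-6,6-dimethyl-1,3,2-dioxasilinan-4-yl]but-3-enoyl chloride | ClC(=O)C/C=C/[C@H]1CC(C)(C)O[Si](C(C)(C)C)(C(C)(C)C)O1
F0 | step 12 | none | none
F3 | step 9 | 2-(benzyloxy)-6-(hydroxymethyl)-4-methylphenol | OCc1cc(C)cc(OCc2ccccc2)c1O
F4 | step 9 | 2-(benzyloxy)-4-methyl-6-{[tri(propan-2-yl)silyl]oxymethyl}phenol | CC(C)[Si](C(C)C)(C(C)C)OCc1cc(C)cc(OCc2ccccc2)c1O
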